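The pitfall is to expect the pace of a batch to follow its charge.

| flask | starting material | partner | free catalyst | time |
|---|---|---|---|---|
| spring | 0.120 M | 0.180 M | 0.0120 M |  |
| autumn | 0.120 M | 0.180 M | 0.0360 M |  |
| winter | 0.360 M | 0.180 M | 0.0120 M |  |
| noon | 0.120 M | 0.540 M | 0.0120 M |  |
| dawn | 0.360 M | 0.540 M | 0.0120 M | 42 min |

- spring run (time / min: [starting material] / M): 2.4: 0.1116; 7.2: 0.0997; 14: 0.0840; 22: 0.0697; 31: 0.0551; 42: 0.0402
- autumn run (time / min: [starting material] / M): 2.4: 0.0978; 7.2: 0.0680; 14: 0.0390; 22: 0.0186; 31: 0.0075; 42: 0.0021
- winter run (time / min: [starting material] / M): 2.4: 0.3506; 7.2: 0.3357; 14: 0.3168; 22: 0.2959; 31: 0.2766; 42: 0.2541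
- noon run (time / min: [starting material] / M): 2.4: 0.1107; 7.2: 0.0954; 14: 0.0750; 22: 0.0564; 31: 0.0406; 42: 0.0259

(standard deviation of a reading: 4 × 10⁻⁴ M)

- Overall: starting material + partner -> product, with free catalyst as catalyst.
- Constant volume, constant temperature.
- What is held in complexes is read along with the free species.
- "The second partner" is partner.
- An order is taken over about fifteen percent of the charge, up and down.

* apparent order in [partner] of the starting rate, round the charge of the spring run (the rate where two percent of its starting material have turned into product)
* apparent order in [free catalyst] of the starting rate, round the charge of the spring run (the rate where two percent of its starting material have turned into product)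
* starting material in the dawn run at 42 min, as a share of the starting material charged

We compare two runs by their clock gain: the time the slower run needs over the time the faster run needs to leave the same fraction of its charge. A gain equal to the ratio of charges means order 1, and a gain of 1 means order 0.

The spring run leaves 33.5% at 42 min, and the noon run leaves 33.8% at 31 min. So the gain from partner reads 1.35, and our order in partner, taken over that stretch of the two runs, is 0.276.

The autumn run leaves 32.5% at 14 min. So the gain from catalyst reads 3.00, and our order in catalyst, taken over that stretch of the two runs, is 1.00.

The dawn run has the starting material of the winter run and the partner of the noon run. The winter run has lost 29.4% of its charge at 42 min. We multiply that loss by the gain from partner, and our estimate for the dawn run at 42 min is 60.3% of its charge left.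

The forecast gives an order in partner of 0.25, an order in free catalyst of 1 and 60% of the charge left in the dawn run, noting that “Noon reaches the same conversions as spring about 1.35 times faster”. Our order in partner stands a little higher.

The flask gives a starting-rate order in partner of 0.47, a starting-rate order in free catalyst of 0.73 and 55.2% of the charge left in the dawn run.

    free catalyst + starting material → loaded catalyst + by-product (8.760 M⁻¹ min⁻¹)
    loaded catalyst + partner → product + free catalyst (2.856 M⁻¹ min⁻¹)
    free catalyst + by-product ⇌ catalyst-by-product complex, settled at all times (8.910 M⁻¹)
    free catalyst + starting material ⇌ idle catalyst-substrate complex, settled at all times (14.10 M⁻¹)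

In the spring run, product reaches half of the charge at 30.5 min, while the reading at 31 min shows 54.1% of the starting material gone. At 42 min, the dawn run has lost 1.52 times the share of its charge that the winter run has lost, higher than the gain of 1.35 we read. Counted on product at a quarter of the charge, the gain of the autumn run over the spring run is 2.46, lower than the 3.00 read on starting material.

The numbers in the tables were generated by integration for an exercise; noise was put on by code.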